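**Retrosynthetic overview**

1. The strategy rests on the two pyranone rings (ring C of each flavone unit). Each holds an O1–C2 bond (O1–C2 in unit 1, O1''–C2'' in the prenylated unit 2) between a phenolic oxygen ortho to the ring carbonyl and the aryl-bearing sp2 carbon, so each is the cycloisomer of an ortho-hydroxyaryl ynone; both are closed together, last.
2. The bis-ynone is obtained by MnO2 oxidation of a bis(propargylic alcohol), built by two acetylide additions: 4-(MOM-oxy)phenylacetylide to the ring D salicylaldehyde, then the ring B acetylide to 2-hydroxy-4,6-bis(MOM-oxy)benzaldehyde (ring A).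
3. The ring B–ring D bond (C3'–C8'') comes from a Suzuki–Miyaura coupling of a ring B boronate (directed ortho-lithiation) with a 3-iodosalicylaldehyde. O7'' is prenylated afterwards at the only non-chelated hydroxyl.
4. Ring order: rings A, B, D and the 4-hydroxyphenyl ring are bought as arenes, both pyranones form in one step, and the five MOM ethers are removed last.

Key step: step 15

Remark: the ring B–ring D axis carries three small ortho substituents and is taken as freely rotating, so no axial configuration is assigned. The carbinol centres made in steps 11 and 13 are formed without control and are erased in step 14.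

**Route**

Step 1
Reactants: 1 2,4,6-trihydroxybenzaldehyde
Product: 2 2-hydroxy-4,6-bis(methoxymethoxy)benzaldehyde
Conditions: MOMCl (2.2 equiv), i-Pr2NEt, CH2Cl2, 0 °C → rt
Reagents that add atoms: chloromethyl methyl ether, COCCl
Why: Williamson-type O-alkylation should stop at the bis-ether because the remaining ortho hydroxyl is hydrogen-bonded to the formyl group.

Step 2
Reactants: 1 2,4,6-trihydroxybenzaldehyde
Product: 3 4-[(tert-butyldimethylsilyl)oxy]-2,6-dihydroxybenzaldehyde
Conditions: TBSCl (1.0 equiv), imidazole, DMF, 0 °C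
Reagents that add atoms: tert-butyldimethylsilyl chloride, CC(C)(C)[Si](C)(C)Cl
Why: Silylation should take the 4-hydroxyl first, since it is para to the formyl group, the most acidic and not chelated; this parks O7'' under a temporary group.

Step 3
Reactants: 3 4-[(tert-butyldimethylsilyl)oxy]-2,6-dihydroxybenzaldehyde
Product: 4 4-[(tert-butyldimethylsilyl)oxy]-2-hydroxy-6-(methoxymethoxy)benzaldehyde
Conditions: MOMCl (1.1 equiv), i-Pr2NEt, CH2Cl2, 0 °C
Reagents that add atoms: chloromethyl methyl ether, COCCl
Why: The two ortho hydroxyls are equivalent, and after the first O-alkylation the other is locked in the hydrogen bond to the aldehyde, so mono-protection is expected.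

Step 4
Reactants: 4 4-[(tert-butyldimethylsilyl)oxy]-2-hydroxy-6-(methoxymethoxy)benzaldehyde
Product: 5 4-[(tert-butyldimethylsilyl)oxy]-2-hydroxy-3-iodo-6-(methoxymethoxy)benzaldehyde
Conditions: BnMe3N·ICl2 (1.0 equiv), CaCO3, CH2Cl2–MeOH, rt, dark
Reagents that add atoms: benzyltrimethylammonium dichloroiodate, C[N+](C)(C)Cc1ccccc1.Cl[I-]Cl
Why: Electrophilic aromatic iodination should enter C3, ortho to the chelated free hydroxyl rather than between the two ethers, as is usual for 2-hydroxy-4,6-dialkoxyaryl carbonyl compounds and 5-hydroxy-7-alkoxychromones; CaCO3 buffers the HCl so the acetal and silyl ether survive.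

Step 5
Reactants: 6 4-iodophenol
Product: 7 1-iodo-4-(methoxymethoxy)benzene
Conditions: MOMCl, i-Pr2NEt, CH2Cl2, 0 °C → rt
Reagents that add atoms: chloromethyl methyl ether, COCCl
Why: Plain Williamson-type acetal formation on a phenol.

Step 6
Reactants: 7 1-iodo-4-(methoxymethoxy)benzene
Product: 8 triisopropyl{[4-(methoxymethoxy)phenyl]ethynyl}silane
Conditions: TIPS-acetylene, PdCl2(PPh3)2 (cat.), CuI (cat.), Et3N, THF, rt → 50 °C
Reagents that add atoms: (triisopropylsilyl)acetylene, C#C[Si](C(C)C)(C(C)C)C(C)C
Why: Sonogashira coupling of an aryl iodide is reliable, and 8 serves both as the source of the terminal alkyne for unit 2 and as the ring B building block.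

Step 7
Reactants: 8 triisopropyl{[4-(methoxymethoxy)phenyl]ethynyl}silane
Product: 9 1-ethynyl-4-(methoxymethoxy)benzene
Conditions: TBAF, THF, 0 °C → rt
Reagents that add atoms: none
Why: Fluoride-induced C–Si cleavage of a silyl alkyne; the acetal is inert to fluoride.

Step 8
Reactants: 8 triisopropyl{[4-(methoxymethoxy)phenyl]ethynyl}silane
Product: 11 2-{2-(methoxymethoxy)-5-[(triisopropylsilyl)ethynyl]phenyl}-4,4,5,5-tetramethyl-1,3,2-dioxaborolane, via aryllithium 10 (not isolated)
Conditions: s-BuLi, TMEDA, THF, −78 °C; then i-PrOBpin, −78 °C → rt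
Reagents that add atoms: 2-isopropoxy-4,4,5,5-tetramethyl-1,3,2-dioxaborolane, CC(C)OB1OC(C)(C)C(C)(C)O1
Why: Directed ortho-metalation next to the MOM ether (the only directing group, two equivalent ortho sites) followed by borate trapping places boron at C3' of ring B; the bulky silyl alkyne is inert at −78 °C.

Step 9
Reactants: 5 4-[(tert-butyldimethylsilyl)oxy]-2-hydroxy-3-iodo-6-(methoxymethoxy)benzaldehyde; 11 ring B pinacol boronate
Product: 13 2,4-dihydroxy-6-(methoxymethoxy)-3-{2-(methoxymethoxy)-5-[(triisopropylsilyl)ethynyl]phenyl}benzaldehyde, via silylated biaryl aldehyde 12 (not isolated)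
Conditions: Pd(OAc)2 (cat.), SPhos, K3PO4, toluene–H2O (10:1), 90 °C; then K2CO3, MeOH, rt
Reagents that add atoms: none
Why: Suzuki–Miyaura coupling with a dialkylbiarylphosphine ligand is the standard answer for tri-ortho-substituted biaryls and tolerates the free phenol, aldehyde and silyl alkyne; carbonate in methanol then removes the phenolic silyl ether (any lost already during the coupling leads to the same product).

Step 10
Reactants: 13 2,4-dihydroxy-6-(methoxymethoxy)-3-{2-(methoxymethoxy)-5-[(triisopropylsilyl)ethynyl]phenyl}benzaldehyde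
Product: 14 2-hydroxy-6-(methoxymethoxy)-3-{2-(methoxymethoxy)-5-[(triisopropylsilyl)ethynyl]phenyl}-4-[(3-methylbut-2-en-1-yl)oxy]benzaldehyde
Conditions: prenyl bromide (1.1 equiv), K2CO3, acetone, rt
Reagents that add atoms: 1-bromo-3-methylbut-2-ene, CC(C)=CCBr
Why: Williamson ether synthesis should be selective for the 4-hydroxyl (para to the formyl group, acidic, not chelated), while the 2-hydroxyl is hydrogen-bonded to the aldehyde and flanked by ring B; installing the prenyl group only now keeps it away from the iodination and the palladium step.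

Step 11
Reactants: 14 prenylated biaryl aldehyde; 9 1-ethynyl-4-(methoxymethoxy)benzene
Product: 16 1-{2-hydroxy-6-(methoxymethoxy)-3-[2-(methoxymethoxy)-5-[(triisopropylsilyl)ethynyl]phenyl]-4-[(3-methylbut-2-en-1-yl)oxy]phenyl}-3-[4-(methoxymethoxy)phenyl]prop-2-yn-1-ol (racemic at the carbinol), via lithium acetylide 15 (not isolated)
Conditions: 9 (3.3 equiv), n-BuLi (3.2 equiv), THF, −78 °C; then 14, −78 °C → rt; aq. NH4Cl
Reagents that add atoms: none
Why: 1,2-Addition of a lithium acetylide to a salicylaldehyde, where the first equivalent deprotonates the phenol and the excess adds to the formyl group; the ring B alkyne stays silylated so it cannot take part.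

Step 12
Reactants: 16 silylated propargylic alcohol
Product: 17 1-{3-[5-ethynyl-2-(methoxymethoxy)phenyl]-2-hydroxy-6-(methoxymethoxy)-4-[(3-methylbut-2-en-1-yl)oxy]phenyl}-3-[4-(methoxymethoxy)phenyl]prop-2-yn-1-ol (racemic)
Conditions: TBAF (2 equiv), THF, 0 °C → rt
Reagents that add atoms: none
Why: Fluoride-induced desilylation frees the ring B alkyne; acetals, prenyl ether and the propargylic alcohol are stable to fluoride.

Step 13
Reactants: 17 terminal alkyne diol; 2 2-hydroxy-4,6-bis(methoxymethoxy)benzaldehyde
Product: 20 bis(propargylic alcohol) bearing the two free ortho phenols (mixture of diastereomers), via trilithium salt 18 (not isolated), via sodium phenoxide 19 (not isolated)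
Conditions: 17, n-BuLi (3.1 equiv), THF, −78 → −20 °C; then 19 [from 2 (1.5 equiv), NaH, THF, 0 °C], −78 °C → rt; aq. NH4Cl
Reagents that add atoms: none
Why: Acetylide 1,2-addition to an aldehyde, run on the polyanion (phenoxide, alkoxide, acetylide) so no proton can quench the acetylide; the cheap aldehyde is pre-deprotonated and used in excess.

Step 14
Reactants: 20 bis(propargylic alcohol)
Product: 21 bis(ortho-hydroxyaryl ynone) on the prenylated biaryl
Conditions: activated MnO2 (excess), CH2Cl2, rt; filtered and used directly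
Reagents that add atoms: none
Why: MnO2 oxidises benzylic–propargylic alcohols chemoselectively to ynones under neutral conditions, leaving phenols, prenyl ether and acetals untouched and erasing both carbinol stereocentres.

Step 15
Reactants: 21 bis(ortho-hydroxyaryl ynone)
Product: 23 penta-MOM ether of the target, via bis-enaminone 22 (not isolated)
Conditions: Et2NH (10 equiv), EtOH–THF, rt, then 60 °C
Reagents that add atoms: none
Why: Diethylamine adds in conjugate fashion to each ynone to give a β-(diethylamino) enone, and the ortho phenol then attacks the amine-bearing β-carbon and expels the amine, a net oxa-Michael addition–elimination. The closest known reaction is the secondary-amine-mediated conversion of ortho-hydroxyaryl (or ortho-silyloxyaryl) ynones into flavones and chromones, here run at two sites of one molecule. Ring C of unit 1 closes 6-endo through the ring A hydroxyl (O1–C2) and ring C of unit 2 closes 6-endo through the ring D hydroxyl next to the biaryl carbon (O1''–C2''); no stereocentre is formed. The step needs 6-endo over 5-exo closure (flavone, not aurone) at both ynones, and the enaminone relay secures this because only the β-carbon is electrophilic. It also needs the right oxygen in unit 2, which the substrate fixes: O5'' is a MOM ether and O7'' a prenyl ether, so the only free hydroxyl ortho to that carbonyl is the one flanked by ring B, giving the 8-aryl flavone. The medium is non-oxidising and only mildly basic, so the prenyl ether and all five acetals should survive.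

Step 16
Reactants: 23 penta-MOM ether of the target
Product: 24 CNP0152943.0 (7''-O-prenyl 3',8''-biapigenin)
Conditions: HCl (ca. 1 M) in MeOH–THF, rt → 40 °C, stopped at full conversion
Reagents that add atoms: none
Why: Acid-catalysed acetal exchange to methanol removes all five phenolic MOM groups; these ionise to the methoxymethyl oxocarbenium ion much faster than the aryl prenyl ether can ionise, so brief mild acid should spare the O7'' prenyl group.

**Compound list**

1 | 2,4,6-trihydroxybenzaldehyde | O=Cc1c(O)cc(O)cc1O | starting material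
2 | 2-hydroxy-4,6-bis(methoxymethoxy)benzaldehyde | O=Cc1c(O)cc(OCOC)cc1OCOC | intermediate
3 | 4-[(tert-butyldimethylsilyl)oxy]-2,6-dihydroxybenzaldehyde | O=Cc1c(O)cc(O[Si](C)(C)C(C)(C)C)cc1O | intermediate
4 | 4-[(tert-butyldimethylsilyl)oxy]-2-hydroxy-6-(methoxymethoxy)benzaldehyde | O=Cc1c(O)cc(O[Si](C)(C)C(C)(C)C)cc1OCOC | intermediate
5 | 4-[(tert-butyldimethylsilyl)oxy]-2-hydroxy-3-iodo-6-(methoxymethoxy)benzaldehyde | O=Cc1c(O)c(I)c(O[Si](C)(C)C(C)(C)C)cc1OCOC | intermediate
6 | 4-iodophenol | Oc1ccc(I)cc1 | starting material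
7 | 1-iodo-4-(methoxymethoxy)benzene | COCOc1ccc(I)cc1 | intermediate
8 | triisopropyl{[4-(methoxymethoxy)phenyl]ethynyl}silane | COCOc1ccc(C#C[Si](C(C)C)(C(C)C)C(C)C)cc1 | intermediate
9 | 1-ethynyl-4-(methoxymethoxy)benzene | COCOc1ccc(C#C)cc1 | intermediate
10 | {2-(methoxymethoxy)-5-[(triisopropylsilyl)ethynyl]phenyl}lithium (not isolated) | [Li]c1cc(C#C[Si](C(C)C)(C(C)C)C(C)C)ccc1OCOC | intermediate
11 | 2-{2-(methoxymethoxy)-5-[(triisopropylsilyl)ethynyl]phenyl}-4,4,5,5-tetramethyl-1,3,2-dioxaborolane | CC1(C)OB(OC1(C)C)c1cc(C#C[Si](C(C)C)(C(C)C)C(C)C)ccc1OCOC | intermediate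
12 | 4-[(tert-butyldimethylsilyl)oxy]-2-hydroxy-6-(methoxymethoxy)-3-{2-(methoxymethoxy)-5-[(triisopropylsilyl)ethynyl]phenyl}benzaldehyde (not isolated) | O=Cc1c(O)c(-c2cc(C#C[Si](C(C)C)(C(C)C)C(C)C)ccc2OCOC)c(O[Si](C)(C)C(C)(C)C)cc1OCOC | intermediate
13 | 2,4-dihydroxy-6-(methoxymethoxy)-3-{2-(methoxymethoxy)-5-[(triisopropylsilyl)ethynyl]phenyl}benzaldehyde | O=Cc1c(O)c(-c2cc(C#C[Si](C(C)C)(C(C)C)C(C)C)ccc2OCOC)c(O)cc1OCOC | intermediate
14 | 2-hydroxy-6-(methoxymethoxy)-3-{2-(methoxymethoxy)-5-[(triisopropylsilyl)ethynyl]phenyl}-4-[(3-methylbut-2-en-1-yl)oxy]benzaldehyde | O=Cc1c(O)c(-c2cc(C#C[Si](C(C)C)(C(C)C)C(C)C)ccc2OCOC)c(OCC=C(C)C)cc1OCOC | intermediate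
15 | lithium [4-(methoxymethoxy)phenyl]acetylide (not isolated) | [Li]C#Cc1ccc(OCOC)cc1 | intermediate
16 | ring D propargylic alcohol with silylated ring B alkyne (racemic) | CC(C)=CCOc1cc(OCOC)c(C(O)C#Cc2ccc(OCOC)cc2)c(O)c1-c1cc(C#C[Si](C(C)C)(C(C)C)C(C)C)ccc1OCOC | intermediate
17 | ring D propargylic alcohol with free ring B ethynyl group (racemic) | CC(C)=CCOc1cc(OCOC)c(C(O)C#Cc2ccc(OCOC)cc2)c(O)c1-c1cc(C#C)ccc1OCOC | intermediate
18 | trilithium salt of 17: phenoxide, alkoxide and acetylide (not isolated) | CC(C)=CCOc1cc(OCOC)c(C(O[Li])C#Cc2ccc(OCOC)cc2)c(O[Li])c1-c1cc(C#C[Li])ccc1OCOC | intermediate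
19 | sodium 2-formyl-3,5-bis(methoxymethoxy)phenolate (not isolated) | [Na+].[O-]c1cc(OCOC)cc(OCOC)c1C=O | intermediate
20 | bis(propargylic alcohol) with free ring A and ring D ortho phenols (diastereomer mixture) | CC(C)=CCOc1cc(OCOC)c(C(O)C#Cc2ccc(OCOC)cc2)c(O)c1-c1cc(C#CC(O)c2c(O)cc(OCOC)cc2OCOC)ccc1OCOC | intermediate
21 | bis(ortho-hydroxyaryl ynone) on the prenylated biaryl | CC(C)=CCOc1cc(OCOC)c(C(=O)C#Cc2ccc(OCOC)cc2)c(O)c1-c1cc(C#CC(=O)c2c(O)cc(OCOC)cc2OCOC)ccc1OCOC | intermediate
22 | bis[β-(diethylamino) enone], alkene geometry undefined (not isolated) | CC(C)=CCOc1cc(OCOC)c(C(=O)C=C(N(CC)CC)c2ccc(OCOC)cc2)c(O)c1-c1cc(C(N(CC)CC)=CC(=O)c2c(O)cc(OCOC)cc2OCOC)ccc1OCOC | intermediate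
23 | penta-MOM ether of the target (5,7,4',5'',4'''-pentakis(methoxymethoxy)-7''-prenyloxy-3',8''-biflavone) | CC(C)=CCOc1cc(OCOC)c2c(=O)cc(-c3ccc(OCOC)cc3)oc2c1-c1cc(-c2cc(=O)c3c(OCOC)cc(OCOC)cc3o2)ccc1OCOC | intermediate
24 | CNP0152943.0, 7''-O-(3-methylbut-2-enyl) 3',8''-biapigenin | CC(C)=CCOc1cc(O)c2c(=O)cc(-c3ccc(O)cc3)oc2c1-c1cc(-c2cc(=O)c3c(O)cc(O)cc3o2)ccc1O | target

**Step count and risks**

Total: 16 steps. Longest linear sequence: 11 steps (1 → 3 → 4 → 5 → 13 → 14 → 16 → 17 → 20 → 21 → 23 → 24; the branch from 6 through 7, 8 and 11 has the same length).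

Steps most likely to fail:

Step 15. One or both ynones could stall at the amine adduct, or a phenoxide could close 5-exo to a benzofuranone, giving mixtures of half-closed material. The fallback closes the rings through the chalcone–flavanone sequence. Setting out from 21, semihydrogenation (H2, Pd/CaCO3 poisoned with Pb(OAc)2, quinoline, EtOAc) would give the bis[(Z)-2'-hydroxychalcone] F1. NaOAc in EtOH at reflux would close both rings by 6-endo-trig oxa-Michael addition to the bis-flavanone F2 (epimer mixture at C2 and C2'', of no consequence). Dehydrogenation with IBX in DMSO at 80 °C would restore both C2=C3 double bonds and come back to the route at 23.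

Step 13. The trilithium salt could aggregate or precipitate, so the acetylide addition could be slow and incomplete. The fallback masks the two hydroxyls so that a simple monoacetylide is used. Setting out from 17, TESCl and imidazole in DMF would give the bis(triethylsilyl) ether F3. LiHMDS (THF, −78 °C) followed by sodium phenoxide 19 would give the silylated adduct F4. TBAF buffered with AcOH (THF, 0 °C) would remove both silyl groups and come back to the route at 20.

Step 9. Protodeboronation of the ortho-alkoxy boronate and reduction of the hindered, electron-rich iodide could outrun the cross-coupling. The fallback is a base-free Negishi coupling. Setting out from 8, aryllithium 10 (made as in step 8) would be transmetalated with ZnCl2 to the arylzinc chloride F5. This would be coupled with 5 (pre-treated with NaH) under Pd(OAc)2/SPhos in THF at 60 °C to give 12, and K2CO3 in MeOH would then give 13, where the route resumes.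

**Further compounds**

F1 | step 15 | bis[(Z)-2'-hydroxychalcone] from semihydrogenation of 21 | CC(C)=CCOc1cc(OCOC)c(C(=O)/C=C\c2ccc(OCOC)cc2)c(O)c1-c1cc(/C=C\C(=O)c2c(O)cc(OCOC)cc2OCOC)ccc1OCOC
F2 | step 15 | penta-MOM bis-flavanone (2,3- and 2'',3''-dihydro analogue of 23, epimer mixture) | CC(C)=CCOc1cc(OCOC)c2C(=O)CC(c3ccc(OCOC)cc3)Oc2c1-c1cc(C2CC(=O)c3c(OCOC)cc(OCOC)cc3O2)ccc1OCOC
F3 | step 13 | bis(triethylsilyl) ether of 17 | CC(C)=CCOc1cc(OCOC)c(C(O[Si](CC)(CC)CC)C#Cc2ccc(OCOC)cc2)c(O[Si](CC)(CC)CC)c1-c1cc(C#C)ccc1OCOC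
F4 | step 13 | bis(triethylsilyl) ether of 20 (silyl groups on the ring D phenol and the unit 2 carbinol) | CC(C)=CCOc1cc(OCOC)c(C(O[Si](CC)(CC)CC)C#Cc2ccc(OCOC)cc2)c(O[Si](CC)(CC)CC)c1-c1cc(C#CC(O)c2c(O)cc(OCOC)cc2OCOC)ccc1OCOC
F5 | step 9 | {2-(methoxymethoxy)-5-[(triisopropylsilyl)ethynyl]phenyl}zinc chloride | Cl[Zn]c1cc(C#C[Si](C(C)C)(C(C)C)C(C)C)ccc1OCOC
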